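All runs were generated by integration with constants of no real substance, noise included.

I began with a slope.

| flask | starting material | partner | second substrate | protic impurity | temperature | remark | time |
|---|---|---|---|---|---|---|---|
| east | 0.10 M | 0.13 M | 0.10 M | 0.010 M | 95 °C | run made earlier |  |
| north | 0.14 M | 0.13 M | 0.10 M | 0.010 M | 106 °C | run made earlier |  |
| south-west | 0.22 M | 0.13 M | 0.10 M | 0.010 M | 95 °C | run made earlier |  |
| south-east | 0.10 M | 0.13 M | 0.10 M | 0.020 M | 106 °C | run made earlier |  |
| epsilon | 0.10 M | 0.130 M (fed, over 1.5 h) | 0.100 M | 0.0100 M |  | the addition at 70 °C, then warmed to 100 °C; the feed brings no volume worth counting | 2.0 h |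
| alpha | 0.10 M | 0.130 M | 0.100 M | 0.0100 M | 100 °C | everything together at the start | 2.0 h |
| eta | 0.10 M | 0.130 M | 0.100 M (fed, over 1.5 h) | 0.0100 M | 100 °C | all else is in the flask from the start; the feed brings no volume worth counting | 2.0 h |
| theta | 0.10 M | 0.130 M (fed, over 1.5 h) | 0.100 M | 0.0100 M | 100 °C | all else is in the flask from the start; the feed brings no volume worth counting | 2.0 h |

east run (percent of the starting material charged)

| time / min | target / % | starting material / % |
|---|---|---|
| 6.00 | 10.9 | 82.9 |
| 20.0 | 13.4 | 72.3 |
| 30.0 | 13.2 | 65.9 |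
| 50.0 | 11.5 | 60.7 |
| 80.0 | 8.7 | 51.6 |
| 90.0 | 7.6 | 48.4 |
| 120 | 5.8 | 43.5 |

north run (percent of the starting material charged)

| time / h | target / % | starting material / % |
|---|---|---|
| 0.133 | 12.9 | 72.0 |
| 0.333 | 10.2 | 58.3 |
| 0.667 | 6.4 | 46.6 |
| 1.00 | 3.1 | 37.1 |
| 1.33 | 1.9 | 32.2 |
| 2.00 | 2.1 | 23.0 |
| 2.50 | 1.4 | 20.0 |

south-west run (percent of the starting material charged)

| time / h | target / % | starting material / % |
|---|---|---|
| 0.133 | 11.5 | 82.3 |
| 0.333 | 12.6 | 76.5 |
| 0.667 | 9.5 | 70.6 |
| 1.00 | 9.1 | 66.5 |
| 1.33 | 6.6 | 61.5 |
| 2.00 | 4.8 | 56.5 |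
| 2.50 | 4.2 | 53.6 |

south-east run (percent of the starting material charged)

| time / h | target / % | starting material / % |
|---|---|---|
| 0.200 | 12.0 | 57.5 |
| 0.667 | 6.1 | 34.1 |
| 1.00 | 4.2 | 25.5 |
| 1.50 | 3.2 | 17.5 |
| 2.50 | 0.2 | 9.8 |

(each reading ± 0.5 percentage points)

- the analysis behind the earlier runs scatters by 0.5 percentage points, standard deviation

1. the flask with the highest amount of target, in percent of the starting material charged ("all alike" if they lie within 1.5 percentage points) (epsilon / alpha / eta / theta / all alike)
2. final target, as a percentage of the starting material charged, in epsilon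
3. final target, as a percentage of the starting material charged, in alpha
4. final target, as a percentage of the starting material charged, in eta
5. final target, as a percentage of the starting material charged, in theta

In the east run target stood at 13.4% at 20.0 min and then fell alongside starting material, so I treated the two as one pool, lost at a single pseudo-first-order constant λ with partner taken at its mean. I assumed that protic impurity removes its equal of starting material early, which leaves 90.0% of the charge in the pool.

The late logarithmic slope of starting material gave λ = 0.305 h⁻¹ in the east run at 95 °C and 0.680 h⁻¹ in the south-east run at 106 °C. Alpha's 100 °C lies near the middle, so I took their geometric mean, 0.455 h⁻¹. Over 2.0 h that made D = 0.911. I call D the drain number, the count of e-foldings the pool goes through in the flask.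

Alpha's pool then ends at 36.2%. The last east reading gave target over starting material as r = 0.133, so target is the pool times r/(r+1), or 4.26%.

Was one number enough? The east curve gave 0.350 h⁻¹ early and 0.286 h⁻¹ late, so the mean hides a drift, and that drift spreads alpha from 3.71% to 4.50%.

For epsilon I counted the time at 100 °C alone, so D = 0.228 and target 8.43%. For theta I counted the feed at half weight, so D = 0.569 and target 5.99%. Second substrate stood at 0.10 M in the east run and 0.10 M in the south-east run, so I read nothing about its feed and gave eta alpha's number. Epsilon came first in my reckoning.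

The forecast gave 10% for epsilon, 3.7% for alpha, 4.2% for eta and 6.3% for theta, with epsilon highest, and held that “the drain is nearly frozen at 70 °C”.

The flasks gave 10.9% in epsilon, 4.07% in alpha, 4.08% in eta and 6.52% in theta, with epsilon highest.

    starting material + partner ⇌ target (K = 2.50 L mol⁻¹, k = 0.00770 L mol⁻¹ s⁻¹, Ea = 76.0 kJ mol⁻¹, ΔH = 19.0 kJ mol⁻¹)
    second substrate + partner ⇌ second product (K = 3.10 L mol⁻¹, k = 0.0300 L mol⁻¹ s⁻¹, Ea = 85.0 kJ mol⁻¹, ΔH = −59.0 kJ mol⁻¹)
    target → over-reaction product (k = 9.50 × 10⁻⁴ s⁻¹, Ea = 124 kJ mol⁻¹)
    starting material + protic impurity → quenched substrate (k = 0.0170 L mol⁻¹ s⁻¹, Ea = 88.0 kJ mol⁻¹)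
    2 second substrate → self-condensation product (k = 0.0540 L mol⁻¹ s⁻¹, Ea = 79.0 kJ mol⁻¹)
    (constants at 100 °C)

In alpha at 2.00 h target was made at 0.834 of the rate at which it was used up, and starting material plus target stood at 33.7%, a drain number of 0.984 beside my 0.911. Theta held 47.1% as starting material plus target at 2.00 h, a drain number of 0.647 beside my 0.569.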